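## The problem

Compound 17 is a trans-2-aryl-3-(hydroxymethyl)-2,3-dihydrobenzofuran. Its dihydrofuran ring B (O1–C2–C3–C3a–C7a) is fused to arene ring A, which carries a methoxy group at C7 and a 3-(sulfooxy)propyl chain at C5; C2 bears the guaiacyl ring C. The two adjacent stereocentres, C2 (S) and C3 (R), have to be made as one enantiomer. C2 is benzylic, bonded to O1 and para to an oxygen of ring C, so it ionises easily under acid and, once the phenol is free, under base. C3 is not acidic and cannot be corrected later, and inverting C2 in a cis isomer would give the enantiomer of 17. C2 must therefore be set absolutely first and then direct C3 under kinetic control, and any cis isomer can only be removed. Three hydroxyl groups (phenol, C9–OH, chain OH) must be told apart, because only the chain oxygen carries the sulfate; the sulfate monoester is strongly acidic, very polar and solvolysed by hot acid, so it belongs late and may be followed only by mild steps. The enabling feature is C3: it holds both the bond to C3a and the oxygenated carbon C9, which is the pattern left when an aryl radical at C3a adds to the internal carbon of a vinyl group on C2 (five atoms away through C7a–O1–C2) and the terminal carbon is oxygenated. Rings A and C, with all their substituents, are available as dihydroconiferyl alcohol 1 and O-benzylvanillin 4.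

## Retrosynthesis

**Sulfate and the three hydroxyls (17 ⇒ 16 ⇒ 15 ⇒ 14 ⇒ 13).** No skeletal bond is cut here; the S–O bond and three protecting groups are removed in thought. The sulfate is placed on 14, in which only the chain hydroxyl is free. The phenol is a benzyl ether, C9–OH is the tetramethylpiperidinyl ether that the key step itself leaves behind, and the chain hydroxyl of 13 is a silyl ether. The three masks fall by three different mechanisms (fluoride, zinc reduction of N–O, hydrogenolysis), so no protecting step is spent on C9 and nothing acidic or basic touches the ionisable C2–O1 bond once the sulfate is present. Each unmasking is asked to leave the sulfate ester and the benzylic ether intact.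

**Ring B (13 ⇒ 11 + 12).** The bonds C3–C3a and C9–O are cut together. This leaves aryl iodide 11, an allyl aryl ether that already holds O1–C2 with its configuration, and the nitroxide 12. Cutting C2–C3 or O1–C2 at this stage would leave C3 to be built at ester oxidation level or require a cis-to-trans correction. The chosen cut removes the ring, one stereocentre and the C9 oxygen in one operation and ends at two flat aromatic fragments joined by one ether bond. The forward reaction must close 5-exo and not 6-endo, cyclise before the aryl radical is quenched, oxygenate the primary radical before it is reduced, and place the new CH2 group trans to the C2 aryl group.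

**The ether bond O1–C2 (11 ⇒ 9 + 10, 10 from 3).** The cut gives the linear cinnamyl carbonate 9 and the aryloxide 10 of iodophenol 3. A displacement at a preformed secondary benzylic centre (Mitsunobu or halide) would fight ionisation and allylic transposition at a donor-substituted benzylic carbon. The iridium-catalysed allylic etherification makes the C–O bond and the stereocentre together from an achiral carbonate and gives the branched isomer that carries the vinyl group needed later. It must deliver branched over linear ether, high enantiomeric purity, and tolerance of an aryl iodide and of an aryloxide substituted at both ortho positions.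

**The ring A fragment (3 ⇒ 2 ⇒ 1).** Cutting O–Si and C–I leads to dihydroconiferyl alcohol 1, which already has ring A, the methoxy group and the three-carbon chain. Iodination is placed before silylation: the phenoxide directs iodine to its only free ortho position, and the iodine then shields the phenol so that the silyl chloride takes the primary alcohol alone.

**The ring C fragment (9 ⇒ 8 ⇒ 7 ⇒ 4 + 5).** The carbonate comes from cinnamyl alcohol 8, this from ester 7, and the C=C bond of 7 from O-benzylvanillin 4 and phosphonate 5 (through its carbanion 6). These three routine steps ask only for E geometry, which the stabilised phosphonate gives.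

## Roads not taken

**Alternative 1: flavanone ring contraction.** The cut is C3–C3a, made by a 1,2-shift: flavanone A1 would be treated with PhI(OAc)2 and H2SO4 in trimethyl orthoformate, the ring A carbon would migrate from C4 to C3, and the former C4 would leave the ring as the methyl ester of A2.
- Merits: no tin is used. More importantly, C3 of A2 is α to an ester, so the trans relationship can be secured by equilibration. On this point the road is better than the chosen plan, where a cis isomer can only be separated.
- Weak points: C2 of A1 is configurationally labile (retro-oxa-Michael opening) and the step runs in sulfuric acid. Migration of ring C instead of ring A is favoured by donors on ring C, which the pivalate only partly tempers. The silyl ether and the electron-rich ring A must survive oxidant and acid. C9 arrives as an ester, and its reduction strips the pivalate and creates a second primary alcohol that must then be distinguished from the chain hydroxyl. A1 itself needs C-acylation of ring A, condensation and an asymmetric ring closure.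
- Comparison: against the correctable ester, the chosen plan offers neutral conditions at C2, C9 at the alcohol oxidation level and already masked, and a clearly shorter sequence.

**Alternative 2: rhodium carbenoid C–H insertion.** The cut is C2–C3: diazo ester A3 would lose N2 on Rh2(S-DOSP)4 and the carbenoid carbon would insert into the benzylic C–H bond of the O–CH2–aryl ether to give cis ester A4.
- Merits: both stereocentres come from one catalytic asymmetric step, the electron-rich benzylic C–H bond is a good insertion site, and epimerisation of A4 at C3 would give the trans series. In stereocontrol this road is probably stronger than the chosen plan, because the absolute configuration is set in the ring-forming step and the relative one is thermodynamically adjustable.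
- Weak points: A3 needs an arylacetic ester ortho to the phenol oxygen of ring A, which dihydroconiferyl alcohol does not offer, followed by diazo transfer. Two donor-rich arenes can intercept the carbenoid. C9 is again an ester, so a reduction and extra protecting-group steps are needed to keep C9–OH apart from the chain hydroxyl before sulfation.
- Comparison: the chosen plan sets against it a two-fragment convergence through the phenol itself, no change of oxidation state at C9, and a C9 oxygen that arrives carrying its own orthogonal protecting group.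

**Alternative 3: benzene ring from a pyrone–alkyne Diels–Alder reaction.** The cuts are C3a–C7a and C4–C5: on heating, pyrone A5 would add across its tethered alkyne and lose CO2, closing rings A and B together to give A6.
- Merits: no radical and no tin are involved, and ring closure raises no diastereoselectivity question because both stereocentres are already in A5. The C9 oxygen is a benzyl ether, so after sulfation a single hydrogenolysis would free C9–OH and the phenol; the end game is one step shorter than in the chosen plan.
- Weak points: the stereochemical problem is only moved into the acyclic chain of A5, which needs its own asymmetric synthesis. The ionisable benzylic ether bond must still be formed, now with a poorly nucleophilic pyrone hydroxyl. The reaction needs high temperature on a benzylic propargylic ether, and it rebuilds an arene that can be bought complete.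
- Comparison: the chosen plan accepts one more deprotection and gains a much shorter approach to the cyclisation substrate.

Key step: step 7

Assumption: sulfate monoesters 15, 16 and 17 are written as the free hydrogen sulfates to match the target; in practice they would be handled as sodium salts after a NaHCO3 work-up and the counter-ion exchanged for a proton only at the final isolation, so the counter-ion is left out of names, SMILES and bookkeeping.

## Route

Step 1
Reactants: 1 dihydroconiferyl alcohol [4-(3-hydroxypropyl)-2-methoxyphenol]
Product: 2 4-(3-hydroxypropyl)-2-iodo-6-methoxyphenol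
Conditions: I2 (1.05 equiv), NaHCO3, THF/H2O, 0 °C to rt
Reagents that add atoms: iodine, II
Why: Electrophilic aromatic iodination of the phenoxide; the para position carries the chain and one ortho position the methoxy group, so iodine should enter the only free ortho carbon (the future C3a), and the aliphatic alcohol is inert.

Step 2
Reactants: 2 4-(3-hydroxypropyl)-2-iodo-6-methoxyphenol
Product: 3 4-{3-[(tert-butyldimethylsilyl)oxy]propyl}-2-iodo-6-methoxyphenol
Conditions: TBSCl (1.1 equiv), imidazole, CH2Cl2, 0 °C
Reagents that add atoms: tert-butyldimethylsilyl chloride, CC(C)(C)[Si](C)(C)Cl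
Why: Silyl ether formation; the unhindered primary alcohol should react well before the phenol, which is flanked by iodine and methoxy.

Step 3
Reactants: 4 4-benzyloxy-3-methoxybenzaldehyde (O-benzylvanillin), 5 triethyl phosphonoacetate
Product: 7 ethyl (2E)-3-(4-benzyloxy-3-methoxyphenyl)prop-2-enoate, via sodium phosphonate carbanion 6 (not isolated)
Conditions: 5, NaH, THF, 0 °C; then 4, 0 °C to rt
Reagents that add atoms: none
Why: Horner–Wadsworth–Emmons olefination; the stabilised phosphonate carbanion gives the E-cinnamate under thermodynamic control of the elimination.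

Step 4
Reactants: 7 ethyl (2E)-3-(4-benzyloxy-3-methoxyphenyl)prop-2-enoate
Product: 8 (2E)-3-(4-benzyloxy-3-methoxyphenyl)prop-2-en-1-ol
Conditions: i-Bu2AlH (2.2 equiv), CH2Cl2, −78 °C; aq. KNaC4H4O6 work-up
Reagents that add atoms: none
Why: 1,2-Reduction of an α,β-unsaturated ester by the aluminium hydride gives the allylic alcohol without touching the alkene or the benzyl ether.

Step 5
Reactants: 8 (2E)-3-(4-benzyloxy-3-methoxyphenyl)prop-2-en-1-ol
Product: 9 (2E)-3-(4-benzyloxy-3-methoxyphenyl)prop-2-en-1-yl methyl carbonate
Conditions: ClCO2Me, pyridine, CH2Cl2, 0 °C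
Reagents that add atoms: methyl chloroformate, COC(=O)Cl
Why: Acylation of the primary allylic alcohol; the methyl carbonate is the standard leaving group for iridium-catalysed allylic substitution.

Step 6
Reactants: 3 4-{3-[(tert-butyldimethylsilyl)oxy]propyl}-2-iodo-6-methoxyphenol, 9 (2E)-3-(4-benzyloxy-3-methoxyphenyl)prop-2-en-1-yl methyl carbonate
Product: 11 (S)-1-(4-benzyloxy-3-methoxyphenyl)prop-2-en-1-yl 4-{3-[(tert-butyldimethylsilyl)oxy]propyl}-2-iodo-6-methoxyphenyl ether, via lithium aryloxide 10 (not isolated)
Conditions: 3 (1.3 equiv), n-BuLi, THF, 0 °C; then 9, [Ir(cod)Cl]2 (2 mol%), (Sa,Sc,Sc)-O,O′-(1,1′-binaphthyl-2,2′-diyl) N,N-bis(1-phenylethyl)phosphoramidite (4 mol%), THF, 50 °C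
Reagents that add atoms: none
Why: Iridium-catalysed asymmetric allylic etherification: the cyclometalated iridium–phosphoramidite complex ionises 9 to a π-allyl complex and aryloxide 10 attacks the aryl-substituted terminus to give the branched ether. C2 is set by the chiral ligand, whose antipode is chosen to give the S ether, and the blocked ortho positions of 10 exclude C-allylation while the aryl iodide is not activated by this catalyst.

Step 7
Reactants: 11 (S)-1-(4-benzyloxy-3-methoxyphenyl)prop-2-en-1-yl 4-{3-[(tert-butyldimethylsilyl)oxy]propyl}-2-iodo-6-methoxyphenyl ether, 12 TEMPO [(2,2,6,6-tetramethylpiperidin-1-yl)oxyl]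
Product: 13 1-{[(2S,3R)-2-(4-benzyloxy-3-methoxyphenyl)-5-{3-[(tert-butyldimethylsilyl)oxy]propyl}-7-methoxy-2,3-dihydrobenzofuran-3-yl]methoxy}-2,2,6,6-tetramethylpiperidine
Conditions: 12 (4 equiv), Bu3SnH (3 equiv, added in portions), PhH, 70 °C
Reagents that add atoms: none
Why: TEMPO abstracts hydrogen from Bu3SnH, and the stannyl radical removes iodine from 11 to give the aryl σ-radical at C3a. This radical adds to the internal vinyl carbon in a 5-exo-trig closure that forms C3–C3a and ring B (O1–C2–C3–C3a–C7a), and the exocyclic primary radical at C9 couples with a second TEMPO to form C9–O. The closest known reaction type is the tin hydride and nitroxide mediated 5-exo-trig cyclisation of aryl halides onto tethered allyl groups with trapping of the cyclised primary radical. Exo closure is the kinetically preferred mode for an aryl radical attacking a monosubstituted alkene through a three-atom tether; hydrogen transfer from C2 would need a strained 1,4-shift, and attack on ring C is slower than attack on the vinyl group. The new stereocentre C3 is controlled by C2: in the chair-like transition state the C2 aryl group sits pseudo-equatorial and the alkene terminus turns away from it, so the CH2 group should end trans to the aryl group, which is 2S,3R. The step needs cyclisation to precede quenching of the aryl radical and oxygenation to precede reduction of the primary radical; the fast ring closure, a low standing concentration of Bu3SnH and an excess of TEMPO secure both. C2 is not touched, so its configuration is carried through, and any minor cis isomer is removed by chromatography at this stage.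

Step 8
Reactants: 13 1-{[(2S,3R)-2-(4-benzyloxy-3-methoxyphenyl)-5-{3-[(tert-butyldimethylsilyl)oxy]propyl}-7-methoxy-2,3-dihydrobenzofuran-3-yl]methoxy}-2,2,6,6-tetramethylpiperidine
Product: 14 3-[(2S,3R)-2-(4-benzyloxy-3-methoxyphenyl)-7-methoxy-3-{[(2,2,6,6-tetramethylpiperidin-1-yl)oxy]methyl}-2,3-dihydrobenzofuran-5-yl]propan-1-ol
Conditions: Bu4NF, THF, 0 °C to rt
Reagents that add atoms: none
Why: Fluoride cleavage of the primary silyl ether; the benzyl ether, the alkoxyamine and the cyclic benzylic ether are inert to fluoride.

Step 9
Reactants: 14 3-[(2S,3R)-2-(4-benzyloxy-3-methoxyphenyl)-7-methoxy-3-{[(2,2,6,6-tetramethylpiperidin-1-yl)oxy]methyl}-2,3-dihydrobenzofuran-5-yl]propan-1-ol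
Product: 15 3-[(2S,3R)-2-(4-benzyloxy-3-methoxyphenyl)-7-methoxy-3-{[(2,2,6,6-tetramethylpiperidin-1-yl)oxy]methyl}-2,3-dihydrobenzofuran-5-yl]propyl hydrogen sulfate
Conditions: SO3·pyridine, pyridine, rt
Reagents that add atoms: sulfur trioxide–pyridine complex, O=S(=O)=O.c1ccncc1
Why: O-Sulfation of the only free hydroxyl by the SO3–amine complex; the phenol and C9–OH are masked and the hindered alkoxyamine nitrogen is not sulfonated.

Step 10
Reactants: 15 3-[(2S,3R)-2-(4-benzyloxy-3-methoxyphenyl)-7-methoxy-3-{[(2,2,6,6-tetramethylpiperidin-1-yl)oxy]methyl}-2,3-dihydrobenzofuran-5-yl]propyl hydrogen sulfate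
Product: 16 3-[(2S,3R)-2-(4-benzyloxy-3-methoxyphenyl)-3-(hydroxymethyl)-7-methoxy-2,3-dihydrobenzofuran-5-yl]propyl hydrogen sulfate
Conditions: Zn dust, AcOH/THF/H2O, 50 °C
Reagents that add atoms: none
Why: Reductive cleavage of the alkoxyamine N–O bond by zinc in acetic acid frees C9–OH; a primary alkyl sulfate, the benzyl ether and the C2–O1 bond should withstand warm dilute acetic acid.

Step 11
Reactants: 16 3-[(2S,3R)-2-(4-benzyloxy-3-methoxyphenyl)-3-(hydroxymethyl)-7-methoxy-2,3-dihydrobenzofuran-5-yl]propyl hydrogen sulfate
Product: 17 3-[(2S,3R)-2-(4-hydroxy-3-methoxyphenyl)-3-(hydroxymethyl)-7-methoxy-2,3-dihydrobenzofuran-5-yl]propyl hydrogen sulfate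
Conditions: H2 (1 atm), Pd/C, MeOH, rt
Reagents that add atoms: none
Why: Catalytic hydrogenolysis of the aryl benzyl ether, which is expected to be much faster than cleavage of the cyclic benzylic O1–C2 bond; the neutral medium leaves the sulfate and both stereocentres untouched.

## Compound list

1 | dihydroconiferyl alcohol, 4-(3-hydroxypropyl)-2-methoxyphenol | COc1cc(CCCO)ccc1O | starting material
2 | 4-(3-hydroxypropyl)-2-iodo-6-methoxyphenol | COc1cc(CCCO)cc(I)c1O | intermediate
3 | 4-{3-[(tert-butyldimethylsilyl)oxy]propyl}-2-iodo-6-methoxyphenol | COc1cc(CCCO[Si](C)(C)C(C)(C)C)cc(I)c1O | intermediate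
4 | 4-benzyloxy-3-methoxybenzaldehyde | COc1cc(C=O)ccc1OCc1ccccc1 | starting material
5 | triethyl phosphonoacetate | CCOC(=O)CP(=O)(OCC)OCC | starting material
6 | sodium salt of the triethyl phosphonoacetate carbanion | CCOC(=O)[CH-]P(=O)(OCC)OCC.[Na+] | intermediate (not isolated)
7 | ethyl (2E)-3-(4-benzyloxy-3-methoxyphenyl)prop-2-enoate | CCOC(=O)/C=C/c1ccc(OCc2ccccc2)c(OC)c1 | intermediate
8 | (2E)-3-(4-benzyloxy-3-methoxyphenyl)prop-2-en-1-ol | OC/C=C/c1ccc(OCc2ccccc2)c(OC)c1 | intermediate
9 | (2E)-3-(4-benzyloxy-3-methoxyphenyl)prop-2-en-1-yl methyl carbonate | COC(=O)OC/C=C/c1ccc(OCc2ccccc2)c(OC)c1 | intermediate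
10 | lithium 4-{3-[(tert-butyldimethylsilyl)oxy]propyl}-2-iodo-6-methoxyphenolate | [Li+].COc1cc(CCCO[Si](C)(C)C(C)(C)C)cc(I)c1[O-] | intermediate (not isolated)
11 | (S)-1-(4-benzyloxy-3-methoxyphenyl)prop-2-en-1-yl 4-{3-[(tert-butyldimethylsilyl)oxy]propyl}-2-iodo-6-methoxyphenyl ether | COc1cc([C@H](C=C)Oc2c(OC)cc(CCCO[Si](C)(C)C(C)(C)C)cc2I)ccc1OCc1ccccc1 | intermediate
12 | TEMPO, (2,2,6,6-tetramethylpiperidin-1-yl)oxyl | CC1(C)CCCC(C)(C)N1[O] | starting material
13 | 1-{[(2S,3R)-2-(4-benzyloxy-3-methoxyphenyl)-5-{3-[(tert-butyldimethylsilyl)oxy]propyl}-7-methoxy-2,3-dihydrobenzofuran-3-yl]methoxy}-2,2,6,6-tetramethylpiperidine | COc1cc([C@H]2Oc3c(OC)cc(CCCO[Si](C)(C)C(C)(C)C)cc3[C@@H]2CON2C(C)(C)CCCC2(C)C)ccc1OCc1ccccc1 | intermediate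
14 | 3-[(2S,3R)-2-(4-benzyloxy-3-methoxyphenyl)-7-methoxy-3-{[(2,2,6,6-tetramethylpiperidin-1-yl)oxy]methyl}-2,3-dihydrobenzofuran-5-yl]propan-1-ol | COc1cc([C@H]2Oc3c(OC)cc(CCCO)cc3[C@@H]2CON2C(C)(C)CCCC2(C)C)ccc1OCc1ccccc1 | intermediate
15 | 3-[(2S,3R)-2-(4-benzyloxy-3-methoxyphenyl)-7-methoxy-3-{[(2,2,6,6-tetramethylpiperidin-1-yl)oxy]methyl}-2,3-dihydrobenzofuran-5-yl]propyl hydrogen sulfate | COc1cc([C@H]2Oc3c(OC)cc(CCCOS(=O)(=O)O)cc3[C@@H]2CON2C(C)(C)CCCC2(C)C)ccc1OCc1ccccc1 | intermediate
16 | 3-[(2S,3R)-2-(4-benzyloxy-3-methoxyphenyl)-3-(hydroxymethyl)-7-methoxy-2,3-dihydrobenzofuran-5-yl]propyl hydrogen sulfate | COc1cc([C@H]2Oc3c(OC)cc(CCCOS(=O)(=O)O)cc3[C@@H]2CO)ccc1OCc1ccccc1 | intermediate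
17 | 3-[(2S,3R)-2-(4-hydroxy-3-methoxyphenyl)-3-(hydroxymethyl)-7-methoxy-2,3-dihydrobenzofuran-5-yl]propyl hydrogen sulfate (CNP0220090.1) | COc1cc([C@H]2Oc3c(OC)cc(CCCOS(=O)(=O)O)cc3[C@@H]2CO)ccc1O | target

## Step count and least certain steps

Total: 11 steps. Longest linear sequence: 9 steps (steps 3, 4, 5, 6, 7, 8, 9, 10, 11 from 4); the ring A branch (steps 1 and 2) joins at step 6.

**Step 7 (key step).** The most likely failure is interception of the chain carriers: stannyl radicals couple with the nitroxide, conversion stalls, and the extra tin hydride then reduces the cyclised radical instead of leaving it to be oxygenated. The second concern is incomplete facial discrimination by the C2 aryl group, which would cost material as the cis isomer. Fallback: starting from 11, the cyclisation is run as an aerobic tin hydride reaction (Bu3SnH under dry air in toluene, then PPh3), in which O2 traps the primary radical and the hydroperoxide is reduced. This gives [(2S,3R)-2-(4-benzyloxy-3-methoxyphenyl)-5-{3-[(tert-butyldimethylsilyl)oxy]propyl}-7-methoxy-2,3-dihydrobenzofuran-3-yl]methanol F1. Acetylation (Ac2O, pyridine) gives the C9 acetate F2; HF·pyridine removes the silyl group to give the chain alcohol F3; SO3·pyridine gives the sulfate acetate F4; and K2CO3 in MeOH removes the acetate and returns to the route at 16. This path also avoids the zinc reduction of step 10 on a sulfate.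

**Step 6.** The branched product is itself an allylic aryl ether with a donor-substituted aryl group and a fairly good aryloxide leaving group. The catalyst may therefore re-ionise it, with drift towards the linear ether and loss of enantiomeric purity; attack by the doubly ortho-substituted aryloxide may also be slow. The sense of induction of the chosen ligand antipode has to be confirmed on the first run, and the other antipode is used if it proves opposite. Fallback: starting from 8 and 3, the configuration is taken from a Sharpless asymmetric epoxidation (Ti(Oi-Pr)4, L-(+)-diisopropyl tartrate, t-BuOOH, 4 Å MS, CH2Cl2, −20 °C) to give [(2S,3S)-3-(4-benzyloxy-3-methoxyphenyl)oxiran-2-yl]methanol F5. The sodium salt of 3 (NaOH, aqueous dioxane, 60 °C) opens the epoxide at the benzylic carbon with inversion to give (2S,3R)-3-(4-benzyloxy-3-methoxyphenyl)-3-{4-[3-(tert-butyldimethylsilyloxy)propyl]-2-iodo-6-methoxyphenoxy}propane-1,2-diol F6. Thiocarbonyldiimidazole converts the diol into the cyclic thionocarbonate (4S)-4-[(R)-(4-benzyloxy-3-methoxyphenyl){4-[3-(tert-butyldimethylsilyloxy)propyl]-2-iodo-6-methoxyphenoxy}methyl]-1,3-dioxolane-2-thione F7, and a Corey–Winter olefination (1,3-dimethyl-2-phenyl-1,3,2-diazaphospholidine, 40 °C) turns it into the vinyl group and returns to the route at 11.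

**Step 1.** Iodination may also occur para to the methoxy group or twice, and the electron-rich phenol may be oxidised by iodine. Fallback: the iodine is bought in place. Starting from 5 and 4-hydroxy-3-iodo-5-methoxybenzaldehyde (5-iodovanillin) F8, a Horner–Wadsworth–Emmons reaction (NaH, 2.2 equiv, THF, through 6) gives ethyl (2E)-3-(4-hydroxy-3-iodo-5-methoxyphenyl)prop-2-enoate F9. Diimide reduction (TsNHNH2, NaOAc, aqueous DME, reflux) saturates the alkene without touching the C–I bond to give ethyl 3-(4-hydroxy-3-iodo-5-methoxyphenyl)propanoate F10, and LiBH4 in THF reduces the ester and returns to the route at 2.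

**Step 2.** The phenol may be silylated alongside the primary alcohol. Fallback: starting from 2, both hydroxyls are silylated (TBSCl, 2.5 equiv, imidazole, DMF) to give tert-butyl{3-[4-(tert-butyldimethylsilyloxy)-3-iodo-5-methoxyphenyl]propoxy}dimethylsilane F11, and the aryl silyl ether alone is cleaved with K2CO3 in MeOH at rt, which returns to the route at 3.

## Further compounds

F1 | step 7 | [(2S,3R)-2-(4-benzyloxy-3-methoxyphenyl)-5-{3-[(tert-butyldimethylsilyl)oxy]propyl}-7-methoxy-2,3-dihydrobenzofuran-3-yl]methanol | COc1cc([C@H]2Oc3c(OC)cc(CCCO[Si](C)(C)C(C)(C)C)cc3[C@@H]2CO)ccc1OCc1ccccc1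
F2 | step 7 | [(2S,3R)-2-(4-benzyloxy-3-methoxyphenyl)-5-{3-[(tert-butyldimethylsilyl)oxy]propyl}-7-methoxy-2,3-dihydrobenzofuran-3-yl]methyl acetate | COc1cc([C@H]2Oc3c(OC)cc(CCCO[Si](C)(C)C(C)(C)C)cc3[C@@H]2COC(C)=O)ccc1OCc1ccccc1
F3 | step 7 | [(2S,3R)-2-(4-benzyloxy-3-methoxyphenyl)-5-(3-hydroxypropyl)-7-methoxy-2,3-dihydrobenzofuran-3-yl]methyl acetate | COc1cc([C@H]2Oc3c(OC)cc(CCCO)cc3[C@@H]2COC(C)=O)ccc1OCc1ccccc1
F4 | step 7 | [(2S,3R)-2-(4-benzyloxy-3-methoxyphenyl)-7-methoxy-5-[3-(sulfooxy)propyl]-2,3-dihydrobenzofuran-3-yl]methyl acetate | COc1cc([C@H]2Oc3c(OC)cc(CCCOS(=O)(=O)O)cc3[C@@H]2COC(C)=O)ccc1OCc1ccccc1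
F5 | step 6 | [(2S,3S)-3-(4-benzyloxy-3-methoxyphenyl)oxiran-2-yl]methanol | COc1cc([C@@H]2O[C@H]2CO)ccc1OCc1ccccc1
F6 | step 6 | (2S,3R)-3-(4-benzyloxy-3-methoxyphenyl)-3-{4-[3-(tert-butyldimethylsilyloxy)propyl]-2-iodo-6-methoxyphenoxy}propane-1,2-diol | COc1cc([C@H]([C@@H](O)CO)Oc2c(OC)cc(CCCO[Si](C)(C)C(C)(C)C)cc2I)ccc1OCc1ccccc1
F7 | step 6 | (4S)-4-[(R)-(4-benzyloxy-3-methoxyphenyl){4-[3-(tert-butyldimethylsilyloxy)propyl]-2-iodo-6-methoxyphenoxy}methyl]-1,3-dioxolane-2-thione | COc1cc([C@H]([C@@H]2COC(=S)O2)Oc2c(OC)cc(CCCO[Si](C)(C)C(C)(C)C)cc2I)ccc1OCc1ccccc1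
F8 | step 1 | 4-hydroxy-3-iodo-5-methoxybenzaldehyde (5-iodovanillin) | COc1cc(C=O)cc(I)c1O
F9 | step 1 | ethyl (2E)-3-(4-hydroxy-3-iodo-5-methoxyphenyl)prop-2-enoate | CCOC(=O)/C=C/c1cc(I)c(O)c(OC)c1
F10 | step 1 | ethyl 3-(4-hydroxy-3-iodo-5-methoxyphenyl)propanoate | CCOC(=O)CCc1cc(I)c(O)c(OC)c1
F11 | step 2 | tert-butyl{3-[4-(tert-butyldimethylsilyloxy)-3-iodo-5-methoxyphenyl]propoxy}dimethylsilane | COc1cc(CCCO[Si](C)(C)C(C)(C)C)cc(I)c1O[Si](C)(C)C(C)(C)C
A1 | alternative 1 | (2S)-8-methoxy-2-(3-methoxy-4-pivaloyloxyphenyl)-6-[3-(tert-butyldiphenylsilyloxy)propyl]chroman-4-one | COc1cc([C@@H]2CC(=O)c3cc(CCCO[Si](c4ccccc4)(c4ccccc4)C(C)(C)C)cc(OC)c3O2)ccc1OC(=O)C(C)(C)C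
A2 | alternative 1 | methyl (2S,3S)-7-methoxy-2-(3-methoxy-4-pivaloyloxyphenyl)-5-[3-(tert-butyldiphenylsilyloxy)propyl]-2,3-dihydrobenzofuran-3-carboxylate (trans) | COc1cc([C@H]2Oc3c(OC)cc(CCCO[Si](c4ccccc4)(c4ccccc4)C(C)(C)C)cc3[C@@H]2C(=O)OC)ccc1OC(=O)C(C)(C)C
A3 | alternative 2 | methyl 2-diazo-2-{2-[(4-benzyloxy-3-methoxybenzyl)oxy]-3-methoxy-5-[3-(tert-butyldimethylsilyloxy)propyl]phenyl}acetate | COC(=O)C(=[N+]=[N-])c1cc(CCCO[Si](C)(C)C(C)(C)C)cc(OC)c1OCc1ccc(OCc2ccccc2)c(OC)c1
A4 | alternative 2 | methyl (2S,3R)-2-(4-benzyloxy-3-methoxyphenyl)-7-methoxy-5-[3-(tert-butyldimethylsilyloxy)propyl]-2,3-dihydrobenzofuran-3-carboxylate (cis) | COc1cc([C@H]2Oc3c(OC)cc(CCCO[Si](C)(C)C(C)(C)C)cc3[C@H]2C(=O)OC)ccc1OCc1ccccc1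
A5 | alternative 3 | 3-{[(1S,2R)-1-(4-benzyloxy-3-methoxyphenyl)-2-(benzyloxymethyl)but-3-yn-1-yl]oxy}-4-methoxy-6-[3-(tert-butyldimethylsilyloxy)propyl]-2H-pyran-2-one | O=c1oc(CCCO[Si](C)(C)C(C)(C)C)cc(OC)c1O[C@H](c1ccc(OCc2ccccc2)c(OC)c1)[C@@H](COCc1ccccc1)C#C
A6 | alternative 3 | (2S,3R)-2-(4-benzyloxy-3-methoxyphenyl)-3-(benzyloxymethyl)-7-methoxy-5-[3-(tert-butyldimethylsilyloxy)propyl]-2,3-dihydrobenzofuran | COc1cc([C@H]2Oc3c(OC)cc(CCCO[Si](C)(C)C(C)(C)C)cc3[C@@H]2COCc2ccccc2)ccc1OCc1ccccc1
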